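**Synthesis proposal for CNP0064734.2, the (3S,4R,3'S,4'S) bis-dihydrocoumarin**

Locants: unprimed for the chromanone on the pentaoxygenated benzene (3,4-cis), primed for the chromanone on the phloroglucinol benzene (3',4'-trans).

Retrosynthesis: after removal of eight benzyl ethers, the unprimed lactone is cut at C3–C4 and O1–C2 (aldehyde 12 plus sulfone 23). The primed lactone is cut at C3'–C4' and O1'–C2' (4-pentenal plus sulfone 6). The C3–C3' bond is never cut; it is the C2–C3 bond of 4-pentenal.
Enabling feature: C2–C3–C3'–C2' is a succinic chain, and each lactone ring (O1, C2, C3, C4, C4a, C8a) is the sum of an acyl enolate (C2, C3) and an ortho-quinone methide (O1, C8a, C4a, C4). Both benzo rings carry oxygen at the two positions flanking C4a, so either oxygen can close the lactone.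
Forward order: all four benzene rings are purchased. The primed lactone is annulated first onto C1–C2 of 4-pentenal, the allyl tail is cut back to an aldehyde, the unprimed lactone is annulated last onto those two carbons, and hydrogenolysis ends the route.
Stereochemistry: C4' comes from a chiral triazolium carbene in the first annulation, and C3' from base equilibration to the trans lactone. C3 and C4 are set together as the kinetic cis pair by the antipodal carbene in the last annulation, which also fixes C3 against C3'. The neutral deprotection preserves them.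

Key step: step 13

Assumption: the (5aR,10bS) triazolium salt is taken to give the (3S,4S) adduct 9 and its antipode the (3S,4R) pair of 25; if the first annulation shows the reverse sense, the two antipodes change places.

**Route**

Step 1
Reactants: 1 2,4,6-trihydroxybenzaldehyde
Product: 2 2,4-bis(benzyloxy)-6-hydroxybenzaldehyde
Conditions: BnBr (2 equiv), K2CO3, DMF, 0 °C to rt
Reagents that add atoms: benzyl bromide, BrCc1ccccc1
Why: Williamson etherification, in which the 4-hydroxyl and one ortho hydroxyl are alkylated while the last ortho hydroxyl, held in a hydrogen bond to the formyl oxygen, should stay free at two equivalents of halide.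

Step 2
Reactants: 2 2,4-bis(benzyloxy)-6-hydroxybenzaldehyde; 3 1-(benzyloxy)-4-bromobenzene
Product: 5 3,5-bis(benzyloxy)-2-{[4-(benzyloxy)phenyl](hydroxy)methyl}phenol (racemic), via aryl Grignard reagent 4 (not isolated)
Conditions: 3, Mg, THF, reflux; then 2, THF, 0 °C to rt; pH 7 phosphate buffer
Reagents that add atoms: none
Why: Grignard formation and 1,2-addition to the aldehyde, in which one equivalent of 4 is consumed by the phenol and a second adds to the carbonyl; the carbinol centre is left racemic because it becomes planar in step 4.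

Step 3
Reactants: 5 3,5-bis(benzyloxy)-2-{[4-(benzyloxy)phenyl](hydroxy)methyl}phenol
Product: 6 3,5-bis(benzyloxy)-2-{[4-(benzyloxy)phenyl](tosyl)methyl}phenol (racemic)
Conditions: p-TolSO2Na, HCO2H, CH2Cl2/H2O, rt
Reagents that add atoms: sodium p-toluenesulfinate, [Na+].Cc1ccc(cc1)S([O-])=O
Why: acid-promoted SN1 exchange of the doubly benzylic hydroxyl for sulfinate (S-alkylation through the stabilised diarylmethyl cation), the standard entry to 2-(sulfonylmethyl)phenol quinone methide precursors.

Step 4
Reactants: 6 3,5-bis(benzyloxy)-2-{[4-(benzyloxy)phenyl](tosyl)methyl}phenol; 7 4-pentenal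
Product: 9 (3S,4S)-3-allyl-5,7-bis(benzyloxy)-4-[4-(benzyloxy)phenyl]chroman-2-one (3,4-cis), via ortho-quinone methide 8 (not isolated)
Conditions: (5aR,10bS)-2-mesityl-5a,10b-dihydro-4H,6H-indeno[2,1-b][1,2,4]triazolo[4,3-d][1,4]oxazin-2-ium chloride (10 mol %), 3,3',5,5'-tetra-tert-butyl-4,4'-diphenoquinone, K2CO3, 4 Å MS, toluene, rt
Reagents that add atoms: none
Why: oxidative N-heterocyclic carbene catalysed formal [4+2] annulation, in which base expels sulfinate from 6 to give methide 8, the aldehyde becomes an acyl azolium whose Z enolate adds to the methide carbon, and the phenoxide closes the lactone; the catalyst sets C4' and the endo-type approach gives the cis C3', which is corrected in step 5.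

Step 5
Reactants: 9 (3S,4S)-3-allyl-5,7-bis(benzyloxy)-4-[4-(benzyloxy)phenyl]chroman-2-one
Product: 10 (3R,4S)-3-allyl-5,7-bis(benzyloxy)-4-[4-(benzyloxy)phenyl]chroman-2-one (3,4-trans)
Conditions: DBU (0.2 equiv), CH2Cl2, rt
Reagents that add atoms: none
Why: thermodynamic epimerisation through the lactone enolate, where reprotonation should place the allyl group trans to the 4-aryl group (held pseudo-axial by the peri benzyloxy group), while C4' has no acidic hydrogen and is untouched.

Step 6
Reactants: 10 (3R,4S)-3-allyl-5,7-bis(benzyloxy)-4-[4-(benzyloxy)phenyl]chroman-2-one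
Product: 12 2-{(3R,4S)-5,7-bis(benzyloxy)-4-[4-(benzyloxy)phenyl]-2-oxochroman-3-yl}acetaldehyde, via vicinal diol 11 (not isolated)
Conditions: OsO4 (cat.), NaIO4, 2,6-lutidine, dioxane/H2O, rt
Reagents that add atoms: osmium tetroxide, O=[Os](=O)(=O)=O (delivers the oxygen); sodium periodate, [Na+].[O-]I(=O)(=O)=O (reloads it)
Why: Lemieux–Johnson oxidation, in which OsO4 dihydroxylates only the terminal alkene (the electron-rich arenes that ozone would attack are inert) and periodate cleaves diol 11 before its secondary hydroxyl can open the aryl lactone, the lutidine buffer keeping C3' from epimerising.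

Step 7
Reactants: 13 2,3,4-trihydroxybenzaldehyde
Product: 14 2,3,4-tris(benzyloxy)benzaldehyde
Conditions: BnBr, K2CO3, DMF, 60 °C
Reagents that add atoms: benzyl bromide, BrCc1ccccc1
Why: exhaustive Williamson etherification of the three phenols under standard carbonate conditions.

Step 8
Reactants: 14 2,3,4-tris(benzyloxy)benzaldehyde
Product: 16 2,3,4-tris(benzyloxy)phenol, via aryl formate 15 (not isolated)
Conditions: mCPBA, CH2Cl2, 0 °C to rt; then K2CO3 (cat.), MeOH, rt
Reagents that add atoms: 3-chloroperbenzoic acid, OOC(=O)c1cccc(Cl)c1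
Why: Baeyer–Villiger (Dakin-type) oxidation of an electron-rich benzaldehyde, in which the aryl group migrates to give formate 15, which is methanolysed in the same flask.

Step 9
Reactants: 16 2,3,4-tris(benzyloxy)phenol
Product: 17 1,2,3,4-tetrakis(benzyloxy)benzene
Conditions: BnBr, K2CO3, DMF, rt
Reagents that add atoms: benzyl bromide, BrCc1ccccc1
Why: Williamson etherification of the single free phenol.

Step 10
Reactants: 17 1,2,3,4-tetrakis(benzyloxy)benzene
Product: 18 1-bromo-2,3,4,5-tetrakis(benzyloxy)benzene
Conditions: NBS (1 equiv), MeCN, 0 °C to rt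
Reagents that add atoms: N-bromosuccinimide, O=C1CCC(=O)N1Br
Why: electrophilic aromatic bromination, where the two free positions are equivalent and each is activated by an ortho and a para benzyloxy group, so one equivalent of NBS in a polar solvent should give the monobromide.

Step 11
Reactants: 18 1-bromo-2,3,4,5-tetrakis(benzyloxy)benzene
Product: 21 2,3,4,5-tetrakis(benzyloxy)phenol, via aryllithium 19 (not isolated), via lithium triisopropoxyborate 20 (not isolated)
Conditions: B(OiPr)3, n-BuLi, THF, −78 °C; then AcOH, 30% H2O2, 0 °C to rt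
Reagents that add atoms: hydrogen peroxide, OO
Why: bromine–lithium exchange with in situ borate trapping (so the aryllithium cannot start a Wittig rearrangement of a benzyl ether), followed by peroxide oxidation of the carbon–boron bond, the usual halide-to-phenol sequence.

Step 12
Reactants: 21 2,3,4,5-tetrakis(benzyloxy)phenol; 22 4-(benzyloxy)benzaldehyde
Product: 23 2,3,4,5-tetrakis(benzyloxy)-6-{[4-(benzyloxy)phenyl](tosyl)methyl}phenol (racemic)
Conditions: p-TolSO2Na, HCO2H, CH2Cl2/H2O, rt
Reagents that add atoms: sodium p-toluenesulfinate, [Na+].Cc1ccc(cc1)S([O-])=O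
Why: three-component Friedel–Crafts-type hydroxyalkylation and sulfinate capture, in which the phenol attacks the protonated aldehyde at its only free position (ortho to the hydroxyl, para to a benzyloxy group) and sulfinate traps the diarylmethyl cation at sulfur; the sulfone carbon is racemic and becomes planar in step 13.

Step 13
Reactants: 12 2-{(3R,4S)-5,7-bis(benzyloxy)-4-[4-(benzyloxy)phenyl]-2-oxochroman-3-yl}acetaldehyde; 23 2,3,4,5-tetrakis(benzyloxy)-6-{[4-(benzyloxy)phenyl](tosyl)methyl}phenol
Product: 25 (3S,4R)-5,6,7,8-tetrakis(benzyloxy)-4-[4-(benzyloxy)phenyl]-3-{(3S,4S)-5,7-bis(benzyloxy)-4-[4-(benzyloxy)phenyl]-2-oxochroman-3-yl}chroman-2-one, via ortho-quinone methide 24 (not isolated)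
Conditions: (5aS,10bR)-2-mesityl-5a,10b-dihydro-4H,6H-indeno[2,1-b][1,2,4]triazolo[4,3-d][1,4]oxazin-2-ium chloride (20 mol %), 3,3',5,5'-tetra-tert-butyl-4,4'-diphenoquinone (1.1 equiv), K2CO3, 4 Å MS, toluene, 0 °C
Reagents that add atoms: none
Why: The carbene adds to the aldehyde of 12, the diphenoquinone oxidises the adduct to the acyl azolium, and carbonate removes one of its activated CH2 protons (far more acidic than the lactone C3'–H, which already sits in its stable trans arrangement) to give the catalyst-bound Z enolate, while the same base expels sulfinate from 23 to give methide 24. The enolate carbon (C3) adds to the methide carbon (C4) with rearomatisation of the pentaoxygenated ring, and the phenoxide so released (O1) acylates the acyl azolium carbon (C2), a 6-exo-trig acyl substitution that closes the lactone fused to that ring and frees the carbene. The closest known reaction is the oxidative carbene-catalysed formal [4+2] annulation of aliphatic aldehydes with ortho-quinone methides made in situ from 2-(sulfonylalkyl)phenols, which gives cis-3,4-disubstituted dihydrocoumarins. C3 and C4 are set together: the endo-type approach of the Z enolate to the E methide, whose aryl group points outward, should make them cis, and the aminoindanol backbone of the catalyst blocks one enolate face and so fixes both absolute configurations and the C3/C3' relationship. The step needs cis selectivity, one enolate face beside the resident C3' centre, and no epimerisation of the new C3; the first rests on the kinetic preference of this annulation and on exchange of methide isomers by reversible sulfinate return, the second on catalyst control (substrate bias from C3' is the open point), and the third on the weak heterogeneous base, low temperature and only a slight excess of oxidant.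

Step 14
Reactants: 25 the octabenzyl ether
Product: 26 (3S,4R)-3-[(3S,4S)-5,7-dihydroxy-4-(4-hydroxyphenyl)-2-oxochroman-3-yl]-5,6,7,8-tetrahydroxy-4-(4-hydroxyphenyl)chroman-2-one (CNP0064734.2)
Conditions: H2 (1 atm), 10% Pd/C, THF/EtOAc, rt; filtration and concentration under argon
Reagents that add atoms: none
Why: heterogeneous catalytic hydrogenolysis of benzyl aryl ethers in a neutral aprotic medium, which should leave the epimerisable cis C3, the aryl lactone C–O bonds and the doubly benzylic C4–H and C4'–H untouched.

**Compound list**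

1 | 2,4,6-trihydroxybenzaldehyde | O=Cc1c(O)cc(O)cc1O | starting material
2 | 2,4-bis(benzyloxy)-6-hydroxybenzaldehyde | O=Cc1c(O)cc(OCc2ccccc2)cc1OCc1ccccc1 | intermediate
3 | 1-(benzyloxy)-4-bromobenzene | Brc1ccc(OCc2ccccc2)cc1 | starting material
4 | [4-(benzyloxy)phenyl]magnesium bromide | Br[Mg]c1ccc(OCc2ccccc2)cc1 | intermediate
5 | 3,5-bis(benzyloxy)-2-{[4-(benzyloxy)phenyl](hydroxy)methyl}phenol (racemic) | OC(c1ccc(OCc2ccccc2)cc1)c1c(O)cc(OCc2ccccc2)cc1OCc1ccccc1 | intermediate
6 | 3,5-bis(benzyloxy)-2-{[4-(benzyloxy)phenyl](tosyl)methyl}phenol (racemic) | Cc1ccc(cc1)S(=O)(=O)C(c1ccc(OCc2ccccc2)cc1)c1c(O)cc(OCc2ccccc2)cc1OCc1ccccc1 | intermediate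
7 | 4-pentenal | C=CCCC=O | starting material
8 | (E)-3,5-bis(benzyloxy)-6-[4-(benzyloxy)benzylidene]cyclohexa-2,4-dien-1-one | O=C1C=C(OCc2ccccc2)C=C(OCc2ccccc2)/C1=C\c1ccc(OCc2ccccc2)cc1 | intermediate
9 | (3S,4S)-3-allyl-5,7-bis(benzyloxy)-4-[4-(benzyloxy)phenyl]chroman-2-one (cis) | C=CC[C@@H]1C(=O)Oc2cc(OCc3ccccc3)cc(OCc3ccccc3)c2[C@@H]1c1ccc(OCc2ccccc2)cc1 | intermediate
10 | (3R,4S)-3-allyl-5,7-bis(benzyloxy)-4-[4-(benzyloxy)phenyl]chroman-2-one (trans) | C=CC[C@H]1C(=O)Oc2cc(OCc3ccccc3)cc(OCc3ccccc3)c2[C@@H]1c1ccc(OCc2ccccc2)cc1 | intermediate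
11 | (3R,4S)-5,7-bis(benzyloxy)-4-[4-(benzyloxy)phenyl]-3-(2,3-dihydroxypropyl)chroman-2-one (both carbinol epimers) | OCC(O)C[C@H]1C(=O)Oc2cc(OCc3ccccc3)cc(OCc3ccccc3)c2[C@@H]1c1ccc(OCc2ccccc2)cc1 | intermediate
12 | 2-{(3R,4S)-5,7-bis(benzyloxy)-4-[4-(benzyloxy)phenyl]-2-oxochroman-3-yl}acetaldehyde | O=CC[C@H]1C(=O)Oc2cc(OCc3ccccc3)cc(OCc3ccccc3)c2[C@@H]1c1ccc(OCc2ccccc2)cc1 | intermediate
13 | 2,3,4-trihydroxybenzaldehyde | O=Cc1ccc(O)c(O)c1O | starting material
14 | 2,3,4-tris(benzyloxy)benzaldehyde | O=Cc1ccc(OCc2ccccc2)c(OCc2ccccc2)c1OCc1ccccc1 | intermediate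
15 | 2,3,4-tris(benzyloxy)phenyl formate | O=COc1ccc(OCc2ccccc2)c(OCc2ccccc2)c1OCc1ccccc1 | intermediate
16 | 2,3,4-tris(benzyloxy)phenol | Oc1ccc(OCc2ccccc2)c(OCc2ccccc2)c1OCc1ccccc1 | intermediate
17 | 1,2,3,4-tetrakis(benzyloxy)benzene | c1cc(OCc2ccccc2)c(OCc2ccccc2)c(OCc2ccccc2)c1OCc1ccccc1 | intermediate
18 | 1-bromo-2,3,4,5-tetrakis(benzyloxy)benzene | Brc1cc(OCc2ccccc2)c(OCc2ccccc2)c(OCc2ccccc2)c1OCc1ccccc1 | intermediate
19 | [2,3,4,5-tetrakis(benzyloxy)phenyl]lithium | [Li]c1cc(OCc2ccccc2)c(OCc2ccccc2)c(OCc2ccccc2)c1OCc1ccccc1 | intermediate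
20 | lithium triisopropoxy[2,3,4,5-tetrakis(benzyloxy)phenyl]borate | [Li+].CC(C)O[B-](OC(C)C)(OC(C)C)c1cc(OCc2ccccc2)c(OCc2ccccc2)c(OCc2ccccc2)c1OCc1ccccc1 | intermediate
21 | 2,3,4,5-tetrakis(benzyloxy)phenol | Oc1cc(OCc2ccccc2)c(OCc2ccccc2)c(OCc2ccccc2)c1OCc1ccccc1 | intermediate
22 | 4-(benzyloxy)benzaldehyde | O=Cc1ccc(OCc2ccccc2)cc1 | starting material
23 | 2,3,4,5-tetrakis(benzyloxy)-6-{[4-(benzyloxy)phenyl](tosyl)methyl}phenol (racemic) | Cc1ccc(cc1)S(=O)(=O)C(c1ccc(OCc2ccccc2)cc1)c1c(O)c(OCc2ccccc2)c(OCc2ccccc2)c(OCc2ccccc2)c1OCc1ccccc1 | intermediate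
24 | (E)-2,3,4,5-tetrakis(benzyloxy)-6-[4-(benzyloxy)benzylidene]cyclohexa-2,4-dien-1-one | O=C1C(OCc2ccccc2)=C(OCc2ccccc2)C(OCc2ccccc2)=C(OCc2ccccc2)/C1=C\c1ccc(OCc2ccccc2)cc1 | intermediate
25 | (3S,4R,3'S,4'S) octabenzyl ether of the target | O=C1Oc2c(OCc3ccccc3)c(OCc3ccccc3)c(OCc3ccccc3)c(OCc3ccccc3)c2[C@@H](c2ccc(OCc3ccccc3)cc2)[C@H]1[C@H]1C(=O)Oc2cc(OCc3ccccc3)cc(OCc3ccccc3)c2[C@@H]1c1ccc(OCc2ccccc2)cc1 | intermediate
26 | CNP0064734.2, (3S,4R)-3-[(3S,4S)-5,7-dihydroxy-4-(4-hydroxyphenyl)-2-oxochroman-3-yl]-5,6,7,8-tetrahydroxy-4-(4-hydroxyphenyl)chroman-2-one | O=C1Oc2c(O)c(O)c(O)c(O)c2[C@@H](c2ccc(O)cc2)[C@H]1[C@H]1C(=O)Oc2cc(O)cc(O)c2[C@@H]1c1ccc(O)cc1 | target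

**Step count and risks**

Total: 14 steps. Longest linear sequence: 8 steps (steps 1–6, 13, 14, or equally steps 7–12, 13, 14).

The annulation of step 13 is the most exposed step. The resident C3' centre may oppose the catalyst and erode facial selectivity. The kinetic cis C3 may epimerise under carbonate. The diphenoquinone may oxidise the pentaoxygenated phenoxide, or over-oxidise the enolate to an unsaturated acyl azolium and so destroy C3'. The fallback removes the oxidant and the inorganic base. It sets out from aldehyde 12, which is chlorinated with N-chlorosuccinimide and catalytic DL-proline in CH2Cl2 to the α-chloro aldehyde F1 (either epimer at the chlorinated carbon serves). With the same triazolium chloride and N,N-diisopropylethylamine in EtOAc at low temperature, F1 should lose chloride from the carbene adduct and give the same Z azolium enolate by internal redox. This enolate is trapped by the methide released from 23, and the fallback comes back to the route at compound 25.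

The annulation of step 4 may suffer from low enantiocontrol at C4', or from loss of the peri-substituted methide 8 to self-condensation before the enolate is formed, or from O-acylation of the phenol by the acyl azolium. The fallback builds the same ring by conjugate addition and sets out from compound 2. Wittig olefination with ethyl (triphenylphosphoranylidene)acetate in hot N,N-diethylaniline should pass through ethyl 3-[2,4-bis(benzyloxy)-6-hydroxyphenyl]acrylate F2 and lactonise to 5,7-bis(benzyloxy)coumarin F3. Rhodium-catalysed asymmetric 1,4-addition of [4-(benzyloxy)phenyl]boronic acid follows, using Rh(acac)(C2H4)2 with the enantiomer of SEGPHOS (5,5'-bis(diphenylphosphino)-4,4'-bi-1,3-benzodioxole) that delivers the 4S centre, in dioxane/H2O. This should give (4S)-5,7-bis(benzyloxy)-4-[4-(benzyloxy)phenyl]chroman-2-one F4. Enolisation with LiN(SiMe3)2 in THF at −78 °C and alkylation with allyl bromide anti to the aryl group should give the trans lactone directly. The fallback comes back to the route at compound 10 and bypasses 9 and the equilibration.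

The condensation of step 12 may go astray in three ways. The diarylmethyl cation may be captured by a second molecule of the phenol instead of sulfinate. The acid may slowly cleave benzyl ethers of the very electron-rich ring. The product may ionise again on isolation. The fallback installs the carbinol carbon stepwise and sets out from compound 21. Ortho-formylation with MgCl2, Et3N and paraformaldehyde in MeCN at reflux should give 2,3,4,5-tetrakis(benzyloxy)-6-hydroxybenzaldehyde F5. Addition of Grignard reagent 4 as in step 2 should give 2,3,4,5-tetrakis(benzyloxy)-6-{[4-(benzyloxy)phenyl](hydroxy)methyl}phenol F6. Sulfinate exchange under the conditions of step 3 comes back to the route at compound 23.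

**Further compounds**

F1 | step 13 | 2-chloro-2-{(3R,4S)-5,7-bis(benzyloxy)-4-[4-(benzyloxy)phenyl]-2-oxochroman-3-yl}acetaldehyde (both epimers at the chlorinated carbon) | O=CC(Cl)[C@H]1C(=O)Oc2cc(OCc3ccccc3)cc(OCc3ccccc3)c2[C@@H]1c1ccc(OCc2ccccc2)cc1
F2 | step 4 | ethyl 3-[2,4-bis(benzyloxy)-6-hydroxyphenyl]acrylate (alkene geometry not defined) | CCOC(=O)C=Cc1c(O)cc(OCc2ccccc2)cc1OCc1ccccc1
F3 | step 4 | 5,7-bis(benzyloxy)-2H-chromen-2-one | O=C1C=Cc2c(OCc3ccccc3)cc(OCc3ccccc3)cc2O1
F4 | step 4 | (4S)-5,7-bis(benzyloxy)-4-[4-(benzyloxy)phenyl]chroman-2-one | O=C1Oc2cc(OCc3ccccc3)cc(OCc3ccccc3)c2[C@H](c2ccc(OCc3ccccc3)cc2)C1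
F5 | step 12 | 2,3,4,5-tetrakis(benzyloxy)-6-hydroxybenzaldehyde | O=Cc1c(O)c(OCc2ccccc2)c(OCc2ccccc2)c(OCc2ccccc2)c1OCc1ccccc1
F6 | step 12 | 2,3,4,5-tetrakis(benzyloxy)-6-{[4-(benzyloxy)phenyl](hydroxy)methyl}phenol (racemic) | OC(c1ccc(OCc2ccccc2)cc1)c1c(O)c(OCc2ccccc2)c(OCc2ccccc2)c(OCc2ccccc2)c1OCc1ccccc1
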